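**Retrosynthetic overview**
- The catechol is unmasked last by hydrogenolysis of a benzyl ether at arene C3. Before that, the stearate is placed on the primary alcohol by lipase transesterification with vinyl stearate.
- Key disconnection: the benzene ring (the only ring) is cut at C2–C3 and C5–C6. Arene C1, its CH neighbours C2 and C6 and the whole 3-hydroxypropyl chain are 3,4-dihydro-2H-pyran-5-carbaldehyde: the formyl carbon and pyran C6 become the two arene CH carbons, and the pyran oxygen becomes the chain-terminal OH.
- C3–C4–C5 with their three differentiated oxygens (OBn, OH, OMe) are 1-(benzyloxy)-3-methoxypropan-2-one; its carbonyl oxygen becomes the C4 phenol.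
- The aldehyde comes from dihydropyran by Vilsmeier formylation; the ketone comes from benzyl glycidyl ether by methanolysis and oxidation.
- Ring order: one ring only, closed in the [3+3] step while the pyran opens.

Key step: step 4

Remark: the target has no stereocentre; benzyl glycidyl ether is used as the racemate, since its only stereocentre becomes the carbonyl carbon in step 3.

**Route**

Step 1
Reactants: 1 3,4-dihydro-2H-pyran
Product: 3 3,4-dihydro-2H-pyran-5-carbaldehyde, via iminium chloride 2 (not isolated)
Conditions: POCl3 (1.1 equiv), DMF (1.5 equiv), CH2Cl2, 0 °C → rt; then aq. NaOAc, 0 °C → rt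
Reagents that add atoms: N,N-dimethylformamide, CN(C)C=O (formyl carbon); water, O (formyl oxygen)
Why: Vilsmeier–Haack formylation, in which the enol ether attacks the chloroiminium ion through its β-carbon (C5), loss of the C5 proton gives the vinylogous iminium salt 2, and buffered hydrolysis releases the vinylogous formate 3; the reaction type is established for cyclic enol ethers such as glycals.

Step 2
Reactants: 4 benzyl glycidyl ether (racemic 2-[(benzyloxy)methyl]oxirane)
Product: 5 1-(benzyloxy)-3-methoxypropan-2-ol (racemic)
Conditions: NaOMe (0.3 equiv), MeOH, 65 °C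
Reagents that add atoms: methanol (delivered as methoxide), CO
Why: Base-catalysed SN2 opening of the terminal epoxide by methoxide at the unhindered CH2 carbon should give the 1,3-dialkoxypropan-2-ol, whose racemic carbinol centre is erased in step 3.

Step 3
Reactants: 5 1-(benzyloxy)-3-methoxypropan-2-ol
Product: 6 1-(benzyloxy)-3-methoxypropan-2-one
Conditions: TEMPO (5 mol %), KBr (10 mol %), NaOCl (1.2 equiv), NaHCO3 buffer, CH2Cl2/H2O, 0 °C
Reagents that add atoms: none
Why: TEMPO/NaOCl (oxoammonium) oxidation of a secondary alcohol to the ketone under buffered biphasic conditions that leave the benzyl and methyl ethers untouched.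

Step 4
Reactants: 3 3,4-dihydro-2H-pyran-5-carbaldehyde; 6 1-(benzyloxy)-3-methoxypropan-2-one
Product: 8 3-[3-(benzyloxy)-4-hydroxy-5-methoxyphenyl]propan-1-ol, via dienone 7 (not isolated)
Conditions: 3 (1.2 equiv), KOtBu (2.2 equiv), THF/tBuOH, Ar, 0 °C, slow addition of 6 by syringe pump, then 50 °C; aq. HCl to pH 5
Reagents that add atoms: none
Why: Proposed new method: KOtBu reversibly enolizes ketone 6, and one α-carbon undergoes a Knoevenagel-type aldol condensation with the non-enolizable formyl group of 3 to give dienone 7, in which pyran C6 is the δ-terminus of a vinylogous β-alkoxy enone. The cross-conjugated enolate at the second α-carbon then attacks C6 in a 6-endo-trig vinylogous Michael addition (equally a 6π electrocyclization of the trienolate), which closes the carbocycle; E1cB expulsion of the ring oxygen opens the pyran to the 3-hydroxypropyl chain, and tautomerization gives the phenolate, so that aromatization makes the cascade irreversible. The closest known reaction types are the base-mediated phenol syntheses from 1,3-disubstituted acetones with malondialdehyde equivalents (nitromalonaldehyde, vinamidinium salts) and the ring-opening recyclizations of aldehyde 3 or of 3-formylchromones with 1,3-dinucleophiles such as acetonedicarboxylates; what is new is a non-activated 1,3-dialkoxyacetone as the C3 dinucleophile. No stereocentre is formed and no regiochemical question arises, because the formyl carbon and C6 both end as arene CH carbons flanking C1, so either α-carbon on either electrophilic carbon gives the same arene with OBn, OH and OMe fixed at C3, C4 and C5 by the ketone. The selectivity needed is cross-condensation over self-condensation of 6; it is secured by the non-enolizable aldehyde in slight excess, by the slow addition that keeps 6 dilute, and by the reversibility of ketone self-aldol against the irreversible aromatizing path.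

Step 5
Reactants: 8 3-[3-(benzyloxy)-4-hydroxy-5-methoxyphenyl]propan-1-ol; 9 vinyl stearate (ethenyl octadecanoate)
Product: 10 3-[3-(benzyloxy)-4-hydroxy-5-methoxyphenyl]propyl octadecanoate
Conditions: Candida antarctica lipase B on acrylic resin (Novozym 435), 9 (1.5 equiv), MTBE, 45 °C
Reagents that add atoms: none
Why: Lipase-catalysed irreversible transesterification with an enol ester, in which the serine hydrolase acylates the unhindered primary alcohol but not the di-ortho-substituted phenol and tautomerization of the released vinyl alcohol to acetaldehyde drives the reaction.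

Step 6
Reactants: 10 3-[3-(benzyloxy)-4-hydroxy-5-methoxyphenyl]propyl octadecanoate
Product: 11 3-(3,4-dihydroxy-5-methoxyphenyl)propyl octadecanoate
Conditions: H2 (1 atm), 10% Pd/C, EtOAc, rt
Reagents that add atoms: none
Why: Hydrogenolysis of the benzyl aryl ether over Pd/C under neutral conditions should free the catechol while the aliphatic ester, the methyl ether and the arene stay intact.

**Compound list**
1 | 3,4-dihydro-2H-pyran | C1CC=COC1 | starting material
2 | N-[(3,4-dihydro-2H-pyran-5-yl)methylidene]-N-methylmethanaminium chloride | C[N+](C)=CC1=COCCC1.[Cl-] | intermediate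
3 | 3,4-dihydro-2H-pyran-5-carbaldehyde | O=CC1=COCCC1 | intermediate
4 | benzyl glycidyl ether, 2-[(benzyloxy)methyl]oxirane (racemic) | C(OCc1ccccc1)C1CO1 | starting material
5 | 1-(benzyloxy)-3-methoxypropan-2-ol (racemic) | COCC(O)COCc1ccccc1 | intermediate
6 | 1-(benzyloxy)-3-methoxypropan-2-one | COCC(=O)COCc1ccccc1 | intermediate
7 | (3E)-1-(benzyloxy)-4-(3,4-dihydro-2H-pyran-5-yl)-3-methoxybut-3-en-2-one | CO/C(=C/C1=COCCC1)C(=O)COCc1ccccc1 | intermediate
8 | 3-[3-(benzyloxy)-4-hydroxy-5-methoxyphenyl]propan-1-ol | OCCCc1cc(OC)c(O)c(OCc2ccccc2)c1 | intermediate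
9 | vinyl stearate (ethenyl octadecanoate) | CCCCCCCCCCCCCCCCCC(=O)OC=C | starting material
10 | 3-[3-(benzyloxy)-4-hydroxy-5-methoxyphenyl]propyl octadecanoate | CCCCCCCCCCCCCCCCCC(=O)OCCCc1cc(OC)c(O)c(OCc2ccccc2)c1 | intermediate
11 | 3-(3,4-dihydroxy-5-methoxyphenyl)propyl octadecanoate | CCCCCCCCCCCCCCCCCC(=O)OCCCc1cc(O)c(O)c(OC)c1 | target

**Step count and risks**
Total step count: 6. Longest linear sequence: 5 steps (steps 2, 3, 4, 5, 6 from benzyl glycidyl ether).

Steps most likely to fail:

1. Step 4. The weakly acidic dialkoxyacetone may enolize too slowly or self-condense, the aldehyde may be degraded by the base before the second C–C bond forms, and the electron-rich phenolate may be oxidized by traces of air.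
The fallback sets out from aldehyde 3 and comes back to the route at target 11. It replaces the ketone enolate by a Lewis-acid-activated 1,3-bis(silyl enol ether) of a β-ketoester. This formal [3+3] salicylate synthesis is a known reaction type for 2-substituted 3-alkoxyacroleins, malondialdehyde acetals and 3-formylchromones. Methyl 4-methoxyacetoacetate (COCC(=O)CC(=O)OC) would be silylated with Me3SiCl/Et3N to methyl 4-methoxy-3-(trimethylsilyloxy)but-2-enoate F1. A second silylation with LiN(iPr)2/Me3SiCl in THF at −78 °C would give 1,4-dimethoxy-1,3-bis(trimethylsilyloxy)buta-1,3-diene F2. Both are expected as mixtures of geometric isomers, which is of no consequence for the arene. F2 and 3 with TMSOTf in CH2Cl2 (−78 → 20 °C), then Et3N/EtOH to complete pyran opening and aromatization, should give methyl 2-hydroxy-5-(3-hydroxypropyl)-3-methoxybenzoate F3. The ester is then exchanged for the missing phenol oxygen in three operations. LiAlH4 in THF should give 2-(hydroxymethyl)-4-(3-hydroxypropyl)-6-methoxyphenol F4. MnO2 in CH2Cl2 should oxidize only the benzylic alcohol to 2-hydroxy-5-(3-hydroxypropyl)-3-methoxybenzaldehyde F5. Dakin oxidation (H2O2, NaOH) should give 3-(3,4-dihydroxy-5-methoxyphenyl)propan-1-ol F6. Lipase acylation of F6 with vinyl stearate 9 under the conditions of step 5 is selective for primary alcohols beside catechols and should give 11 directly, without a benzyl group.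

2. Step 5. Transesterification with the long-chain, sparingly soluble acyl donor may stall, or chemoselectivity may erode through acylation of the phenol.
The fallback sets out from 8 and comes back at target 11. It replaces the enzymatic selectivity by protection. Phenol-selective O-benzylation (BnBr, K2CO3, acetone, reflux) should give 3-[3,4-bis(benzyloxy)-5-methoxyphenyl]propan-1-ol F7. Acylation with stearoyl chloride (CCCCCCCCCCCCCCCCCC(=O)Cl), pyridine and DMAP in CH2Cl2 should give 3-[3,4-bis(benzyloxy)-5-methoxyphenyl]propyl octadecanoate F8. Hydrogenolysis (H2, Pd/C, EtOAc) should remove both benzyl groups and give 11.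

3. Step 1. The HCl released may oligomerize the acid-sensitive enol ether, and the vinylogous ester may be opened hydrolytically during work-up.
The fallback sets out from 1 and comes back at aldehyde 3. It replaces the Vilsmeier reagent by Lewis-acid acetal chemistry. BF3·OEt2-catalysed addition of triethyl orthoformate (CCOC(OCC)OCC) to 1 at 0 °C should give 3-(diethoxymethyl)-2-ethoxyoxane F9 as a diastereomer mixture. Acid treatment (TsOH, wet toluene, distillation of ethanol) should hydrolyse the acetals and eliminate ethanol to give 3.

**Further compounds**
F1 | step 4 | methyl 4-methoxy-3-(trimethylsilyloxy)but-2-enoate (E/Z mixture) | COCC(O[Si](C)(C)C)=CC(=O)OC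
F2 | step 4 | 1,4-dimethoxy-1,3-bis(trimethylsilyloxy)buta-1,3-diene (mixture of geometric isomers) | COC=C(O[Si](C)(C)C)C=C(OC)O[Si](C)(C)C
F3 | step 4 | methyl 2-hydroxy-5-(3-hydroxypropyl)-3-methoxybenzoate | COC(=O)c1cc(CCCO)cc(OC)c1O
F4 | step 4 | 2-(hydroxymethyl)-4-(3-hydroxypropyl)-6-methoxyphenol | OCc1cc(CCCO)cc(OC)c1O
F5 | step 4 | 2-hydroxy-5-(3-hydroxypropyl)-3-methoxybenzaldehyde | O=Cc1cc(CCCO)cc(OC)c1O
F6 | step 4 | 3-(3,4-dihydroxy-5-methoxyphenyl)propan-1-ol | OCCCc1cc(O)c(O)c(OC)c1
F7 | step 5 | 3-[3,4-bis(benzyloxy)-5-methoxyphenyl]propan-1-ol | OCCCc1cc(OC)c(OCc2ccccc2)c(OCc2ccccc2)c1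
F8 | step 5 | 3-[3,4-bis(benzyloxy)-5-methoxyphenyl]propyl octadecanoate | CCCCCCCCCCCCCCCCCC(=O)OCCCc1cc(OC)c(OCc2ccccc2)c(OCc2ccccc2)c1
F9 | step 1 | 3-(diethoxymethyl)-2-ethoxyoxane (diastereomer mixture, racemic) | CCOC1OCCCC1C(OCC)OCC
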